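**Retrosynthetic overview**
1. 2,3,4,6-Tetrabromoindole ⇒ 4,6-dibromoindole. The two pyrrole-ring bromines go on last (C3, then C2) by electrophilic bromination, and the two benzene-ring bromines are bought in.
2. 4,6-Dibromoindole ⇒ ethyl 4,6-dibromoindole-2-carboxylate, by saponification and protodecarboxylation.
3. Indole ester ⇒ ethyl (Z)-2-azido-3-(2,4-dibromophenyl)acrylate. Azide thermolysis closes N–C7a; the pyrrole ring is the only ring formed, built onto the purchased benzene ring.
4. Azidoacrylate ⇒ 2,4-dibromobenzaldehyde + ethyl azidoacetate. An intermolecular aldol condensation makes the indole C2–C3 bond, which is the key C–C bond.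
5. Ethyl azidoacetate ⇒ ethyl bromoacetate + NaN3.

Assumption: the target is planar and has no stereocentre, so no enantiomer question arises. The only stereo-element in the route is the Z-alkene of compound 6, which disappears on cyclisation.

**Step 1**
Reactants: 1 ethyl bromoacetate
Product: 2 ethyl azidoacetate
Conditions: NaN3 (1.2 equiv), acetone/H2O 3:1, rt, 16 h; extract into Et2O, concentrate cold, use crude, do not distil
Reagents that add atoms: sodium azide, [Na+].[N-]=[N+]=[N-]
Why: SN2 displacement of an activated primary α-bromo ester by azide is fast and clean, and no stereocentre is involved.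

**Step 2**
Reactants: 2 ethyl azidoacetate; 3 2,4-dibromobenzaldehyde
Product: 6 ethyl (Z)-2-azido-3-(2,4-dibromophenyl)acrylate, via azidoacetate sodium enolate 4 (not isolated), via racemic aldol adduct 5 (not isolated)
Conditions: 2 (3.5 equiv), NaOEt (3.5 equiv), EtOH, −15 °C → 0 °C, 5 h; pour onto ice/aq. NH4Cl, filter
Reagents that add atoms: none
Why: In this intermolecular aldol condensation (first stage of the Hemetsberger–Knittel sequence), enolate 4 adds to the non-enolisable aldehyde 3 to forge the future indole C2–C3 bond, E1cB loss of hydroxide from 5 erases both transient stereocentres and gives the favoured Z-alkene (aryl trans to the ester), and the aryl bromides are inert to cold ethoxide.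

**Step 3**
Reactants: 6 ethyl (Z)-2-azido-3-(2,4-dibromophenyl)acrylate
Product: 8 ethyl 4,6-dibromo-1H-indole-2-carboxylate, via 2H-azirine ester 7 (not isolated)
Conditions: xylenes, reflux (140 °C), slow addition of 6 to 0.05 M final concentration, 2 h
Reagents that add atoms: none
Why: In the Hemetsberger–Knittel indole synthesis, thermal loss of N2 through azirine 7 delivers the nitrogen onto the only free ortho position of the aryl ring (the other carries Br), so a single regioisomer forms in which the former C2 and C4 bromines become indole C4 and C6.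

**Step 4**
Reactants: 8 ethyl 4,6-dibromo-1H-indole-2-carboxylate
Product: 10 4,6-dibromo-1H-indole-2-carboxylic acid, via sodium carboxylate 9 (not isolated)
Conditions: NaOH (3 equiv), EtOH/H2O 3:1, 80 °C, 2 h; then 2 M HCl to pH 2, filter
Reagents that add atoms: sodium hydroxide, [Na+].[OH-]
Why: Saponification is driven to completion by formation of carboxylate 9, the aryl bromides and the indole NH are untouched, and the acid precipitates on acidification.

**Step 5**
Reactants: 10 4,6-dibromo-1H-indole-2-carboxylic acid
Product: 11 4,6-dibromo-1H-indole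
Conditions: Cu powder (0.1 equiv), quinoline, 220 °C, N2, 1–2 h (until gas evolution stops); EtOAc, wash with 2 M HCl
Reagents that add atoms: none
Why: Copper-catalysed thermal protodecarboxylation is the classical way to remove the C2 acid group of an indole, C2 being protonated as CO2 leaves, and without added base or ligand the aryl bromides couple only slowly.

**Step 6**
Reactants: 11 4,6-dibromo-1H-indole
Product: 13 2,3,4,6-tetrabromo-1H-indole, via 3,4,6-tribromo-1H-indole 12 (not isolated)
Conditions: NBS (1.03 equiv), silica gel, dry CH2Cl2, 0 °C, 30 min, dark; then NBS (1.03 equiv), rt, 2 h; filter, wash with aq. Na2S2O3/NaHCO3, quick chromatography, store cold and dark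
Reagents that add atoms: N-bromosuccinimide, O=C1CCC(=O)N1Br
Why: In two successive electrophilic aromatic brominations, the enamine-like C3 reacts first to give 12, the second equivalent fills the only remaining pyrrole position C2, and the benzene ring, deactivated by two bromines, does not compete while NBS is held to about two equivalents.

**Compound list**
1 | ethyl bromoacetate | CCOC(=O)CBr | starting material
2 | ethyl azidoacetate | CCOC(=O)CN=[N+]=[N-] | intermediate
3 | 2,4-dibromobenzaldehyde | O=Cc1ccc(Br)cc1Br | starting material
4 | sodium enolate of ethyl azidoacetate (not isolated) | CCOC([O-])=CN=[N+]=[N-].[Na+] | intermediate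
5 | ethyl 2-azido-3-(2,4-dibromophenyl)-3-hydroxypropanoate, racemic diastereomer mixture (not isolated) | CCOC(=O)C(N=[N+]=[N-])C(O)c1ccc(Br)cc1Br | intermediate
6 | ethyl (Z)-2-azido-3-(2,4-dibromophenyl)acrylate | CCOC(=O)/C(N=[N+]=[N-])=C/c1ccc(Br)cc1Br | intermediate
7 | ethyl 2-(2,4-dibromophenyl)-2H-azirine-3-carboxylate, racemic (not isolated) | CCOC(=O)C1=NC1c1ccc(Br)cc1Br | intermediate
8 | ethyl 4,6-dibromo-1H-indole-2-carboxylate | CCOC(=O)c1cc2c(Br)cc(Br)cc2[nH]1 | intermediate
9 | sodium 4,6-dibromo-1H-indole-2-carboxylate (not isolated) | [Na+].[O-]C(=O)c1cc2c(Br)cc(Br)cc2[nH]1 | intermediate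
10 | 4,6-dibromo-1H-indole-2-carboxylic acid | OC(=O)c1cc2c(Br)cc(Br)cc2[nH]1 | intermediate
11 | 4,6-dibromo-1H-indole | Brc1cc(Br)c2cc[nH]c2c1 | intermediate
12 | 3,4,6-tribromo-1H-indole (not isolated) | Brc1cc(Br)c2c(Br)c[nH]c2c1 | intermediate
13 | 2,3,4,6-tetrabromo-1H-indole | Brc1cc(Br)c2c(Br)c(Br)[nH]c2c1 | target

**Totals**
Total step count: 6. Longest linear sequence: 6 steps (1 → 13); counted from aldehyde 3 it is 5 steps.

**Three steps most likely to fail**

**Step 2 (aldol condensation).**
- Risk: the azidoacetate enolate decomposes with loss of N2 in base. The ortho-bromo aldehyde is hindered. The hydroxide released can hydrolyse the ester.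
- Fallback, setting out from 3 and coming back at 6: the carbon skeleton is made first and the azide is put on afterwards.
- Aldehyde 3 is olefinated with triethyl phosphonoacetate (Horner–Wadsworth–Emmons; LiCl, DBU, MeCN, rt) to ethyl (E)-3-(2,4-dibromophenyl)acrylate F1.
- Br2 in CH2Cl2 at 0 °C adds anti to give racemic ethyl (2R*,3S*)-2,3-dibromo-3-(2,4-dibromophenyl)propanoate F2.
- NaN3 (3 equiv) in DMF at rt replaces the α-bromide, and HBr is eliminated across the acidified α-position. This gives the same Z-azidoacrylate 6, which enters step 3.

**Step 5 (protodecarboxylation).**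
- Risk: at 220 °C with copper, partial loss or coupling of aryl bromide and tar formation are possible.
- Fallback, setting out from 8 and coming back at 13: the carboxyl group is exchanged directly for the last bromine instead of for hydrogen.
- Ester 8 is brominated at C3 (NBS 1.05 equiv, DMF, rt) to ethyl 3,4,6-tribromo-1H-indole-2-carboxylate F3.
- F3 is saponified (NaOH, EtOH/H2O), evaporated and dried to sodium 3,4,6-tribromo-1H-indole-2-carboxylate F4.
- The salt is treated with Bu4NBr3 (1.0 equiv) in dry MeCN at 50–80 °C. Ionic ipso-bromodecarboxylation places bromine on C2 as CO2 leaves and gives 13, bypassing 10, 11 and 12.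

**Step 6 (double bromination of the free NH indole).** This is the most delicate step.
- Risk: NH 3-bromo- and 2,3-dibromoindoles are sensitive to acid, light and moisture (oxindole formation). Excess NBS could attack C5 or C7.
- Fallback, setting out from 11 and coming back at 13: the bromination is run on a stabilised N-carbamate.
- Indole 11 is acylated (ClCO2Me, Et3N, DMAP cat., CH2Cl2) to methyl 4,6-dibromo-1H-indole-1-carboxylate F5.
- Br2 (2.2 equiv, CH2Cl2, rt to reflux) brominates C3 and C2 to give robust, crystallisable methyl 2,3,4,6-tetrabromo-1H-indole-1-carboxylate F6.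
- K2CO3 in MeOH at rt removes the carbamate as the last operation and delivers 13.

**Further compounds**
F1 | step 2 | ethyl (E)-3-(2,4-dibromophenyl)acrylate | CCOC(=O)/C=C/c1ccc(Br)cc1Br
F2 | step 2 | ethyl (2R*,3S*)-2,3-dibromo-3-(2,4-dibromophenyl)propanoate, racemic, one enantiomer drawn | CCOC(=O)[C@@H](Br)[C@@H](Br)c1ccc(Br)cc1Br
F3 | step 5 | ethyl 3,4,6-tribromo-1H-indole-2-carboxylate | CCOC(=O)c1[nH]c2cc(Br)cc(Br)c2c1Br
F4 | step 5 | sodium 3,4,6-tribromo-1H-indole-2-carboxylate | [Na+].[O-]C(=O)c1[nH]c2cc(Br)cc(Br)c2c1Br
F5 | step 6 | methyl 4,6-dibromo-1H-indole-1-carboxylate | COC(=O)n1ccc2c(Br)cc(Br)cc21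
F6 | step 6 | methyl 2,3,4,6-tetrabromo-1H-indole-1-carboxylate | COC(=O)n1c(Br)c(Br)c2c(Br)cc(Br)cc21
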